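## Retrosynthetic overview
1. The side chain is finished last. C14-OH comes from a CBS reduction, C9-OH from an SeO2 allylic hydroxylation, and the 12-acetate from a selective acylation. The C12–C13 bond comes from a Felkin aldol of methyl isopropenyl ketone on the lactol of a 6,12-olide.
2. The Δ2 alkene comes from a C3 ketone by kinetic enol triflation and formate hydrogenolysis.
3. Second ring: transannular cationic C1–C5 closure (4π-conrotatory, hydride-terminated) of a ten-membered 3-oxo-1E,4E,10(18)-triene. This gives the trans 5/7 fusion.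
4. First ring: C6–C7 closure of an acyclic C15 hydroxy-trienal. The distal isopropylidene attacks the C6 aldehyde and a methyl proton is lost to give the isopropenyl group, which is the C1–C10 closure of the polyprenyl chain in aldehyde form.
5. The acyclic chain is built from three C5 units (isopropenylacetylene, prenyl bromide, C5 acetal-enal). The fourth C5 unit is the ketone of line 1.

Assumption: dictyol numbering is used throughout (ring C1–C10; side chain C11–C16; C17 = 4-CH3, C18 = 10-CH2, C19 = 11-CH3, C20 = 15-CH3); the C3 carbinol centre is sacrificial, and 5 is taken as the purchasable industrial C5 carotenoid building block.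

## Route

Step 1
Reactants: 1 2-methylbut-1-en-3-yne; 2 1-bromo-3-methylbut-2-ene (prenyl bromide)
Product: 4 7-methyl-3-methylideneoct-6-en-1-yne, via dipotassio enyne 3 (not isolated)
Conditions: n-BuLi/t-BuOK (2.1 equiv each), THF–hexane, −78 → −20 °C; 2 (1.0 equiv), −78 °C; H2O
Reagents that add atoms: none
Why: Lochmann–Schlosser double metalation gives the acetylide/allyl dianion, whose far more basic and symmetrical allyl terminus is alkylated selectively by the primary allylic bromide (SN2), so the terminal alkyne is kept for step 2 and no stereocentre is formed.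

Step 2
Reactants: 4 7-methyl-3-methylideneoct-6-en-1-yne; 5 (E)-4,4-dimethoxy-2-methylbut-2-enal
Product: 9 (2E,4S,5E)-4-hydroxy-3,11-dimethyl-7-methylidenedodeca-2,5,10-trienal, via dienylborane 6 (not isolated), via dienylzinc 7 (not isolated), via acetal carbinol 8 (not isolated)
Conditions: Cy2BH, toluene, 0 °C → rt; Me2Zn, (−)-MIB (5 mol %), −78 °C; 5, −20 °C; H2O; then PPTS (cat.), acetone–H2O, 0 °C
Reagents that add atoms: water, O
Why: Oppolzer–Radinov-type catalytic asymmetric alkenylzinc addition: syn-hydroboration of the terminal alkyne fixes the 1E geometry, B→Zn exchange gives the dienylzinc, the (−)-MIB–zinc catalyst delivers it 1,2 to the Si face of the enal to set the sacrificial 3S carbinol, and mild acetal hydrolysis then unmasks the C6 enal, whose acceptor character protects the bis-allylic alcohol from ionisation.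

Step 3
Reactants: 9 (2E,4S,5E)-4-hydroxy-3,11-dimethyl-7-methylidenedodeca-2,5,10-trienal
Product: 10 (1S,2E,4S,5E,10S)-3-methyl-7-methylidene-10-(prop-1-en-2-yl)cyclodeca-2,5-diene-1,4-diol (ten-membered diol; 6-OH and 7-isopropenyl cis)
Conditions: Me2AlCl (3 equiv), CH2Cl2, slow addition of 9 (final 0.5 mM), −78 → −40 °C; H2O
Reagents that add atoms: none
Why: Proposed new method: aluminium complexation makes the C6 enal the only electrophile (the 3-OH is capped as its aluminium alkoxide) and the two E-alkenes put every nearer π-bond geometrically out of reach, so the electron-rich distal isopropylidene attacks C6 through C7 while a methyl proton passes to oxygen in a closed six-centre carbonyl-ene transition state (closest known type: alkylaluminium-chloride-promoted type-I ene macrocyclisation of ω-isopropylidene unsaturated aldehydes to 14-membered isopropenyl carbinols); C6 is set by the 3S centre, whose bulky aluminoxy group avoids the 4-methyl (A1,2 strain) and so forces the chain over one face of the planar C3–C6 enal unit, and C7 is set syn (6-O/C11 cis) because aluminium sits anti to the chain, the proton goes to the lone pair syn to it, and C8 turns away from the metal.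

Step 4
Reactants: 10 ten-membered diol
Product: 12 (1R,2E,4S,5E,10S)-10-(1-hydroxypropan-2-yl)-3-methyl-7-methylidenecyclodeca-2,5-diene-1,4-diol (C11 epimers), via B-alkyl-9-BBN adduct 11 (not isolated)
Conditions: 9-BBN (3.5 equiv), THF, 0 °C → rt; H2O2, NaOH, 0 °C
Reagents that add atoms: hydrogen peroxide, OO
Why: Brown hydroboration–oxidation, in which 9-BBN discriminates the isolated 1,1-disubstituted isopropenyl group from the trisubstituted Δ4 alkene and the much less reactive conjugated diene and places boron on C12; the new C11 centre may form unselectively because it is fixed by equilibration in step 6.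

Step 5
Reactants: 12 ten-membered triol
Product: 14 ten-membered trienone lactone (3-oxo; 1E,4E; 10(18)-methylidene; cis-6,12-olide; 6R,7S; C11 epimers), via ten-membered lactol 13 (not isolated)
Conditions: TEMPO (20 mol %), PhI(OAc)2 (3.5 equiv), CH2Cl2, rt
Reagents that add atoms: none
Why: Oxoammonium oxidation with oxidative lactonisation: the primary alcohol reacts first, its aldehyde is trapped by the cis 6-OH as the γ-lactol and oxidised on to the lactone (which masks O6), and the bis-allylic 3-OH goes to the cross-conjugated ketone, with no retained stereocentre touched.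

Step 6
Reactants: 14 ten-membered trienone lactone
Product: 16 (1R,4R,5S,6R,7S,11S)-3-oxo-10(18)-methylidene trans-hydroazulene 6,12-olide (H1/H5 trans; 4-CH3 trans to C6; cis-lactone; 11-CH3 on the convex face), via epimeric ketone mixture 15 (not isolated)
Conditions: BF3·OEt2 (1.2 equiv), Et3SiH (5 equiv), CH2Cl2, −78 → −20 °C; H2O; then DBU (0.3 equiv), toluene, 80 °C
Reagents that add atoms: none
Why: Proposed new method: BF3 turns the cross-conjugated dienone, held in the reactive U-shape by the ring, into a 3-oxypentadienyl cation that closes C1–C5 by thermally allowed 4π-conrotation, and Et3SiH reduces the resulting oxyallyl cation before it can lose H1 or H5 (closest known type: silane-interrupted reductive Nazarov cyclisation of acyclic dienones); C5 is attacked on the face carrying C7 with H6 eclipsing the 4-methyl side (A1,3 strain), which puts H5 cis to O6, conrotation of the two E-alkenes makes H1 trans to H5, and DBU then equilibrates the two enolisable centres to 4-CH3 trans to C6 and 11-CH3 on the convex face of the cis-lactone.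

Step 7
Reactants: 16 3-oxo hydroazulene lactone
Product: 18 Δ2-enol triflate of 16 (1S,4R,5S,6R,7S,11S), via potassium enolate 17 (not isolated)
Conditions: KHMDS (1.05 equiv), THF, −78 °C; PhNTf2, −78 → 0 °C; H2O
Reagents that add atoms: N-phenylbis(trifluoromethanesulfonimide), O=S(=O)(N(c1ccccc1)S(=O)(=O)C(F)(F)F)C(F)(F)F
Why: Kinetic enolate O-triflation: the hindered base removes a proton from the C2 methylene rather than the tertiary C4-H or the less acidic lactone C11-H, so the double bond is placed at C2=C3 and no stereocentre changes.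

Step 8
Reactants: 18 Δ2-enol triflate
Product: 19 (3S,3aS,6aR,9S,9aR,9bR)-3,9-dimethyl-6-methylidene-3a,4,5,6,6a,9,9a,9b-octahydroazuleno[4,5-b]furan-2(3H)-one (2,10(18)-diene 6,12-olide)
Conditions: Pd(OAc)2 (5 mol %), PPh3, HCO2H, Et3N, DMF, 60 °C
Reagents that add atoms: none
Why: Palladium-catalysed formate hydrogenolysis of a vinyl triflate (oxidative addition, decarboxylation to Pd–H, reductive elimination) replaces OTf by H without moving the alkene; the lactone C6–O bond is no longer allylic and is inert.

Step 9
Reactants: 19 diene lactone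
Product: 20 6,12-lactol of 19 (anomers)
Conditions: DIBAL-H (1.1 equiv), CH2Cl2, −78 °C; H2O
Reagents that add atoms: none
Why: Half-reduction of a γ-lactone with DIBAL-H stops at the stable aluminium hemiacetal at −78 °C, and nothing else in 19 is reducible.

Step 10
Reactants: 20 lactol; 21 3-methylbut-3-en-2-one
Product: 23 (12S)-6,12-dihydroxy-14-oxo diterpenoid (1R,4S,5R,6R,7S,11S,12S; 2,10(18),15-triene), via lithium enolate 22 (not isolated)
Conditions: LDA (3.1 equiv), 21 (3.0 equiv), THF, −78 °C; then 20, −78 → −40 °C; H2O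
Reagents that add atoms: none
Why: Aldol addition of the kinetic methyl-side lithium enolate to the open hydroxy-aldehyde form of the lithium lactolate, under Felkin–Anh control by C11 (ring carbon C7 as the large group), gives the 11,12-syn product, which is 12S.

Step 11
Reactants: 23 6,12-diol 14-ketone
Product: 24 12-acetate of 23
Conditions: Ac2O (1.2 equiv), pyridine, 0 °C
Reagents that add atoms: acetic anhydride, CC(=O)OC(C)=O
Why: Site-selective acylation: the 6-OH is flanked by the ring-fusion carbon C5 and the branched C7 and is as unreactive as the notoriously hindered 6-OH of the dictyols, so only the 12-OH is esterified, and the cold DMAP-free conditions avoid β-elimination of the β-acetoxy ketone.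

Step 12
Reactants: 24 12-acetate
Product: 25 (9R)-9-hydroxy derivative of 24
Conditions: SeO2 (0.3 equiv), t-BuOOH (3 equiv), CH2Cl2, 0 °C → rt
Reagents that add atoms: selenium dioxide (catalytic oxygen carrier), O=[Se]=O; tert-butyl hydroperoxide, CC(C)(C)OO
Why: Selenium dioxide allylic hydroxylation (ene reaction followed by [2,3]-shift) returns the alkene to C10=C18 and oxidises the only allylic CH2 (C9; the competing C1-H and C4-H are tertiary and the side-chain isopropenyl is deactivated by the ketone), and the reagent approaches from the face of H1, opposite O6 and the C7 side chain, so oxygen arrives on that face and gives 9R.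

Step 13
Reactants: 25 9-hydroxy 14-ketone
Product: 26 target CNP0151410.1 (1R,4S,5R,6R,7S,9R,11S,12S,14R)
Conditions: (S)-Me-CBS (0.3 equiv), catecholborane (4 equiv), toluene, −78 °C; H2O
Reagents that add atoms: none
Why: Corey–Bakshi–Shibata reduction, in which the isopropenyl group is the large substituent and CH2 the small one, so the (S)-oxazaborolidine delivers hydride 1,2 to give 14R (12,14-syn), while catecholborane at −78 °C spares the alkenes and the acetate.

## Compound list
1 | 2-methylbut-1-en-3-yne | C=C(C)C#C | starting material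
2 | 1-bromo-3-methylbut-2-ene | CC(C)=CCBr | starting material
3 | dipotassio enyne (acetylide/allyl dianion of 1) | [K]C#CC(=C)C[K] | intermediate
4 | 7-methyl-3-methylideneoct-6-en-1-yne | C#CC(=C)CCC=C(C)C | intermediate
5 | (E)-4,4-dimethoxy-2-methylbut-2-enal | O=C/C(C)=C/C(OC)OC | starting material
6 | dicyclohexyl[(1E)-7-methyl-3-methylideneocta-1,6-dienyl]borane | CC(C)=CCCC(=C)/C=C/B(C1CCCCC1)C1CCCCC1 | intermediate
7 | methyl[(1E)-7-methyl-3-methylideneocta-1,6-dienyl]zinc | CC(C)=CCCC(=C)/C=C/[Zn]C | intermediate
8 | (2E,4S,5E)-1,1-dimethoxy-3,11-dimethyl-7-methylidenedodeca-2,5,10-trien-4-ol | COC(OC)/C=C(C)/[C@@H](O)/C=C/C(=C)CCC=C(C)C | intermediate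
9 | (2E,4S,5E)-4-hydroxy-3,11-dimethyl-7-methylidenedodeca-2,5,10-trienal | O=C/C=C(C)/[C@@H](O)/C=C/C(=C)CCC=C(C)C | intermediate
10 | (1S,2E,4S,5E,10S)-3-methyl-7-methylidene-10-(prop-1-en-2-yl)cyclodeca-2,5-diene-1,4-diol | C=C(C)[C@@H]1CCC(=C)/C=C/[C@H](O)/C(C)=C/[C@@H]1O | intermediate
11 | B-alkyl-9-BBN adduct of 10 at C12 (C11 epimers) | C(B1C2CCCC1CCC2)C(C)[C@@H]1CCC(=C)/C=C/[C@H](O)/C(C)=C/[C@@H]1O | intermediate
12 | (1R,2E,4S,5E,10S)-10-(1-hydroxypropan-2-yl)-3-methyl-7-methylidenecyclodeca-2,5-diene-1,4-diol (C11 epimers) | OCC(C)[C@@H]1CCC(=C)/C=C/[C@H](O)/C(C)=C/[C@@H]1O | intermediate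
13 | ten-membered 6,12-lactol, 3-OH still present (C11 and C12 epimers) | OC3C(C)[C@@H]1CCC(=C)/C=C/[C@H](O)/C(C)=C/[C@@H]1O3 | intermediate
14 | ten-membered trienone lactone (3-oxo; 1E,4E; 10(18)-methylidene; cis-6,12-olide; 6R,7S; C11 epimers) | O=C3C(C)[C@@H]1CCC(=C)/C=C/C(=O)/C(C)=C/[C@@H]1O3 | intermediate
15 | trans-hydroazulen-3-one 6,12-olide, mixture of C4 and C11 epimers | O=C3C(C)[C@@H]1CCC(=C)[C@@H]2CC(=O)C(C)[C@H]2[C@@H]1O3 | intermediate
16 | (1R,4R,5S,6R,7S,11S)-3-oxo-10(18)-methylidene trans-hydroazulene 6,12-olide | O=C3[C@@H](C)[C@@H]1CCC(=C)[C@@H]2CC(=O)[C@H](C)[C@H]2[C@@H]1O3 | intermediate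
17 | potassium Δ2-enolate of 16 | O=C3[C@@H](C)[C@@H]1CCC(=C)[C@@H]2C=C(O[K])[C@H](C)[C@H]2[C@@H]1O3 | intermediate
18 | Δ2-enol triflate of 16 | O=C3[C@@H](C)[C@@H]1CCC(=C)[C@@H]2C=C(OS(=O)(=O)C(F)(F)F)[C@H](C)[C@H]2[C@@H]1O3 | intermediate
19 | (3S,3aS,6aR,9S,9aR,9bR)-3,9-dimethyl-6-methylidene-3a,4,5,6,6a,9,9a,9b-octahydroazuleno[4,5-b]furan-2(3H)-one | O=C3[C@@H](C)[C@@H]1CCC(=C)[C@@H]2C=C[C@H](C)[C@H]2[C@@H]1O3 | intermediate
20 | 6,12-lactol of 19 (anomers) | OC3[C@@H](C)[C@@H]1CCC(=C)[C@@H]2C=C[C@H](C)[C@H]2[C@@H]1O3 | intermediate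
21 | 3-methylbut-3-en-2-one | CC(=O)C(C)=C | starting material
22 | lithium enolate of 21 | [Li]OC(=C)C(C)=C | intermediate
23 | 6,12-dihydroxy-14-oxo diterpenoid (1R,4S,5R,6R,7S,11S,12S) | C=C(C)C(=O)C[C@H](O)[C@@H](C)[C@@H]1CCC(=C)[C@@H]2C=C[C@H](C)[C@H]2[C@@H]1O | intermediate
24 | 12-acetate of 23 | C=C(C)C(=O)C[C@H](OC(C)=O)[C@@H](C)[C@@H]1CCC(=C)[C@@H]2C=C[C@H](C)[C@H]2[C@@H]1O | intermediate
25 | (9R)-9-hydroxy derivative of 24 | C=C(C)C(=O)C[C@H](OC(C)=O)[C@@H](C)[C@@H]1C[C@@H](O)C(=C)[C@@H]2C=C[C@H](C)[C@H]2[C@@H]1O | intermediate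
26 | CNP0151410.1 (1R,4S,5R,6R,7S,9R,11S,12S,14R) | C=C(C)[C@H](O)C[C@H](OC(C)=O)[C@@H](C)[C@@H]1C[C@@H](O)C(=C)[C@@H]2C=C[C@H](C)[C@H]2[C@@H]1O | target

## Step count and risks
Total step count: 13. Longest linear sequence: 13 (1 → 26).

**Step 3 (ten-membered carbonyl-ene closure).** It may give oligomers or the 6,7-anti isomer.
- The fallback sets out from 4 and comes back at 10. It turns the nucleophile into an allylsilane, so the closure no longer depends on C–H transfer.
- SeO2/t-BuOOH oxidises the E-methyl of the isopropylidene of 4 to (E)-2-methyl-6-methylideneoct-2-en-7-yn-1-ol F1.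
- Pd-catalysed silylation of the allylic alcohol with hexamethyldisilane gives the allylsilane F2.
- The step-2 sequence then runs through the silyl dienylborane F3, the silyl dienylzinc F4 and the silyl acetal carbinol F5 to the silyl hydroxy enal F6.
- An intramolecular Hosomi–Sakurai reaction closes C6–C7 (BF3·OEt2 or a tartrate-derived acyloxyborane, EtCN, −78 °C, high dilution). Its open antiperiplanar transition state is syn-selective for E-allylsilanes and gives 10.

**Step 6 (transannular reductive Nazarov closure).** Proton loss from the oxyallyl cation or premature silane reduction may win.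
- The fallback sets out from 14 and comes back at 16. It separates C–C bond formation from the reduction.
- TiCl4 (CH2Cl2, −78 °C) triggers the same conrotatory closure, but the oxyallyl cation is captured at once by chloride from the titanium enolate to give the 2-chloro ketone F7.
- Zn/AcOH then removes chlorine through the zinc enolate, and DBU equilibration gives 16.

**Step 12 (site and facial selectivity of the SeO2 hydroxylation).**
- The fallback sets out from 24 and comes back at 26. It gives up substrate control at C9.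
- The SeO2 oxidation is run without regard to facial selectivity to the 9-epimeric alcohols F8.
- MnO2 oxidises only the allylic 9-OH to the 9,14-dione F9.
- Both α-alkylidene ketones are then reduced in one operation with (S)-Me-CBS/catecholborane. In each ketone the alkenyl carbon is the large group, so the reagent sets 9R and 14R together and gives 26.

Further compounds
F1 | step 3 | (E)-2-methyl-6-methylideneoct-2-en-7-yn-1-ol | C#CC(=C)CC/C=C(C)/CO
F2 | step 3 | [(E)-2-methyl-6-methylideneoct-2-en-7-ynyl]trimethylsilane | C#CC(=C)CC/C=C(C)/C[Si](C)(C)C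
F3 | step 3 | dicyclohexyl[(1E,6E)-7-methyl-3-methylidene-8-(trimethylsilyl)octa-1,6-dienyl]borane | C[Si](C)(C)C/C(C)=C/CCC(=C)/C=C/B(C1CCCCC1)C1CCCCC1
F4 | step 3 | methyl[(1E,6E)-7-methyl-3-methylidene-8-(trimethylsilyl)octa-1,6-dienyl]zinc | C[Si](C)(C)C/C(C)=C/CCC(=C)/C=C/[Zn]C
F5 | step 3 | (2E,4S,5E,10E)-1,1-dimethoxy-3,11-dimethyl-7-methylidene-12-(trimethylsilyl)dodeca-2,5,10-trien-4-ol | COC(OC)/C=C(C)/[C@@H](O)/C=C/C(=C)CC/C=C(C)/C[Si](C)(C)C
F6 | step 3 | (2E,4S,5E,10E)-4-hydroxy-3,11-dimethyl-7-methylidene-12-(trimethylsilyl)dodeca-2,5,10-trienal | O=C/C=C(C)/[C@@H](O)/C=C/C(=C)CC/C=C(C)/C[Si](C)(C)C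
F7 | step 6 | 2-chloro-3-oxo trans-hydroazulene 6,12-olide (C2, C4 and C11 epimers) | O=C3C(C)[C@@H]1CCC(=C)[C@@H]2C(Cl)C(=O)C(C)[C@H]2[C@@H]1O3
F8 | step 12 | 9-hydroxy derivative of 24 as C9 epimers | C=C(C)C(=O)C[C@H](OC(C)=O)[C@@H](C)[C@@H]1CC(O)C(=C)[C@@H]2C=C[C@H](C)[C@H]2[C@@H]1O
F9 | step 12 | 9,14-dione derived from 24 | C=C(C)C(=O)C[C@H](OC(C)=O)[C@@H](C)[C@@H]1CC(=O)C(=C)[C@@H]2C=C[C@H](C)[C@H]2[C@@H]1O
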